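**Strategy.** The route rests on cutting ring B (cyclopentane B1–B5: B1 = spiro carbon shared with dione ring A, B2 = CH–iPr, B3 and B4 = CH2, B5 = pinane C2) at B2–B3. The feature exploited is the isopropyl group on B2 next to the unsubstituted B3: a primary B3 radical, released by cathodic decarboxylation of an N-acyloxyphthalimide, adds 5-exo to the B2 end of a 2-methylpropenyl group on B1, and the resulting tertiary radical becomes isopropyl. One operation closes ring B, forms B2–B3 and sets B2. The precursor is a pinane whose quaternary C2 carries a 2-carboxyethyl arm (as its phthalimide ester) and a CH(CO2Me)CH=CMe2 arm of defined B1 configuration.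

Key step: step 10

Labels: ring A is the six-membered ring made of the spiro carbon B1, the enone carbonyl (C=O between B1 and the methyl-bearing carbon), the methyl-bearing carbon, the methoxy-bearing carbon, the CMe2 carbon and the saturated carbonyl (C=O between the CMe2 carbon and B1). On pinane C2, "syn" means cis to the gem-dimethyl bridge C6 and "anti" means cis to the methylene bridge C7. The faces of ring B are named after the pinane carbon that B5 carries on them (C1 side, C3 side). The pinane core keeps the configuration of (+)-β-pinene throughout.

Remark on stereochemistry: B1 of the radical precursor is not a free centre. It directs B2 (see step 10), so only the (R)-B1 epimer of the radical precursor leads to the B2 configuration of the target; the (S)-epimer would give the B2 epimer. B1 is therefore fixed before step 10 and erased only afterwards.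

Assumption: protonation in step 6 is taken to show no useful bias at B1; the two B1 epimers of the deconjugated ester are taken to be separable by chromatography, and the unwanted (2S)-epimer is taken back through the conditions of step 6.

Remark on the side chain: the carboxyl arm is carried as a silyl ether of the primary alcohol, because an aldehyde set free under acid beside the 2-methylpropenyl group is placed for a citronellal-like carbonyl-ene closure.

**Step 1**
Reactants: 1 (+)-β-pinene
Product: 2 (1S,5R)-nopinone
Conditions: RuCl3·3H2O (2 mol%), NaIO4, EtOAc/MeCN/H2O, rt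
Reagents that add atoms: sodium periodate, [Na+].[O-]I(=O)(=O)=O
Why: Oxidative alkene cleavage by RuO4 formed in situ (Sharpless-type) converts the exocyclic methylidene into the ketone and leaves both bridgehead centres untouched.

**Step 2**
Reactants: 2 (1S,5R)-nopinone; 3 trimethyl phosphonoacetate
Product: 5 methyl 2-(6,6-dimethylbicyclo[3.1.1]heptan-2-ylidene)acetate (E/Z mixture), via sodium phosphonate carbanion 4 (not isolated)
Conditions: NaH, THF, 0 °C; then 2, 65 °C
Reagents that add atoms: none
Why: Horner–Wadsworth–Emmons olefination of the ketone with the stabilised carbanion 4; the alkene geometry is irrelevant because C2 becomes sp3 in step 3.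

**Step 3**
Reactants: 5 methyl 2-(6,6-dimethylbicyclo[3.1.1]heptan-2-ylidene)acetate; 6 (3-bromopropoxy)(tert-butyl)dimethylsilane
Product: 9 methyl 2-{2-anti-[3-(tert-butyldimethylsilyloxy)propyl]-6,6-dimethylbicyclo[3.1.1]heptan-2-yl}acetate (CH2CO2Me syn), via Grignard reagent 7 (not isolated), via silyl ketene acetal 8 (not isolated)
Conditions: 6, Mg, THF, 40 °C; then 5, CuBr·SMe2 (20 mol%), TMSCl, THF, −40 → 0 °C; aq. NH4Cl
Reagents that add atoms: none
Why: Copper-catalysed, TMSCl-accelerated conjugate addition of a Grignard reagent to a β,β-disubstituted enoate (enolate trapped as 8, hydrolysed on work-up); the organocopper attacks C2 from the face away from the gem-dimethyl bridge, the face that also receives hydrogen in hydroboration of 1, so the quaternary centre carries the new arm anti and CH2CO2Me syn.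

**Step 4**
Reactants: 9 methyl 2-{2-anti-[3-(tert-butyldimethylsilyloxy)propyl]-6,6-dimethylbicyclo[3.1.1]heptan-2-yl}acetate; 10 isobutyraldehyde
Product: 12 aldol adduct (β-hydroxy ester, diastereomer mixture), via lithium enolate 11 (not isolated)
Conditions: LiN(i-Pr)2, THF, −78 °C; then 10, −78 °C; AcOH quench at −78 °C
Reagents that add atoms: none
Why: Directed aldol addition of the preformed lithium ester enolate 11 to isobutyraldehyde; the two new stereocentres need no control because both are erased in steps 5 and 6.

**Step 5**
Reactants: 12 aldol adduct
Product: 14 conjugated ester, methyl 4-methylpent-2-enoate carrying the pinane C2 unit at its α-carbon (E/Z mixture), via mesylate 13 (not isolated)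
Conditions: MsCl, Et3N, DMAP (cat.), CH2Cl2, 0 °C; then DBU, 40 °C
Reagents that add atoms: none
Why: Mesylation followed by DBU-induced β-elimination through the ester enolate completes the aldol condensation; either alkene isomer gives the same dienolate in step 6.

**Step 6**
Reactants: 14 conjugated ester
Product: 16 deconjugated ester, methyl (2R)-4-methylpent-3-enoate carrying the pinane C2 unit at B1, via potassium dienolate 15 (not isolated)
Conditions: KN(SiMe3)2, THF, −78 → −40 °C; inverse quench into AcOH/THF, −78 °C; chromatography
Reagents that add atoms: none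
Why: Deconjugative protonation: γ-deprotonation at the isopropyl methine gives dienolate 15 and kinetic protonation at the α-carbon (B1) gives the β,γ-unsaturated ester; B1 is created here without reliable substrate bias, so the (2R)-epimer 16 is isolated by chromatography and the co-formed (2S)-epimer is returned to the same conditions, where it re-enters through the same dienolate.

**Step 7**
Reactants: 16 deconjugated ester
Product: 17 primary alcohol (3-hydroxypropyl arm on pinane C2)
Conditions: camphorsulfonic acid (10 mol%), MeOH/CH2Cl2, 0 °C
Reagents that add atoms: none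
Why: Acid-catalysed methanolysis of the primary silyl ether; the non-basic medium leaves B1–H, the ester and the alkene unchanged.

**Step 8**
Reactants: 17 primary alcohol
Product: 18 carboxylic acid (2-carboxyethyl arm on pinane C2)
Conditions: TEMPO (20 mol%), PhI(OAc)2 (2.2 equiv), MeCN/H2O, rt
Reagents that add atoms: water, O
Why: Oxoammonium (TEMPO) oxidation of the primary alcohol through the aldehyde hydrate to the acid with PhI(OAc)2 as terminal oxidant; the near-neutral medium spares the alkene and B1.

**Step 9**
Reactants: 18 carboxylic acid; 19 N-hydroxyphthalimide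
Product: 20 N-acyloxyphthalimide radical precursor
Conditions: N,N'-diisopropylcarbodiimide, DMAP (10 mol%), CH2Cl2, rt
Reagents that add atoms: none
Why: Carbodiimide (Steglich-type) esterification of the only free acid gives the redox-active ester without touching B1.

**Step 10**
Reactants: 20 N-acyloxyphthalimide radical precursor
Product: 21 ring B methyl ester (spiro-fused cyclopentane; CO2Me on the C1 side, isopropyl on the C3 side)
Conditions: undivided cell, graphite felt cathode, Zn anode, constant current (2.5 F/mol), n-Bu4NPF6, AcOH (3 equiv), t-C12H25SH (20 mol%), DMF, 0.02 M, 25 °C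
Reagents that add atoms: none
Why: Electron transfer from the cathode to the phthalimide unit gives a radical anion that cleaves at N–O and loses CO2, leaving the primary radical at B3; this adds to B2 of the 2-methylpropenyl group, and the tertiary radical so formed takes a hydrogen atom from the thiol, whose thiyl radical is reduced at the cathode and reprotonated by AcOH. The closest known reaction type is the reductive decarboxylative radical cyclisation of N-acyloxyphthalimides, a hex-5-enyl radical closure after single-electron reduction. Ring B closes in the 5-exo-trig mode through a chair-like transition state, since 6-endo attack would have to occur at the fully substituted alkene carbon. The new stereocentre B2 is set by B1: allylic 1,3-strain with the cis methyl group of the alkene holds the B1–H bond in the alkene plane, so the tether on pinane C2 reaches the alkene face opposite CO2Me and isopropyl ends trans to the ester, which for (R)-B1 is the C3 side of ring B as in the target. The step needs cyclisation to outrun hydrogen transfer to the primary radical, which the quaternary C2 (gem-dialkyl effect), the tertiary product radical and the low stationary thiol concentration should secure. Because the radical site lies two carbons away from pinane C2, the cyclobutane is never flanked by a radical or cationic centre and cannot fragment.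

**Step 11**
Reactants: 21 ring B methyl ester
Product: 22 ring B carboxylic acid
Conditions: NaSEt, DMF, 100 °C; then 1 M HCl
Reagents that add atoms: none
Why: Nucleophilic O-demethylation (bimolecular substitution at the methyl group by ethanethiolate) frees the acid without attack at the crowded carbonyl; B1 may epimerise without consequence because it becomes trigonal in step 14.

**Step 12**
Reactants: 22 ring B carboxylic acid
Product: 24 ring B ethyl ketone, via dilithium gem-diolate 23 (not isolated)
Conditions: EtLi (3 equiv), Et2O, 0 °C → rt; inverse quench into 1 M HCl, 0 °C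
Reagents that add atoms: ethyllithium, [Li]CC
Why: Ketone synthesis from a carboxylic acid with two equivalents of organolithium: the lithium carboxylate adds EtLi to give the stable gem-diolate 23, which collapses to the ketone only on acidic quench, so no tertiary alcohol forms.

**Step 13**
Reactants: 24 ring B ethyl ketone; 25 methyl 3-chloro-2,2-dimethyl-3-oxopropanoate
Product: 26 diketo ester (B1 carries the chain C(=O)–CH(Me)–C(=O)–CMe2–CO2Me)
Conditions: MgBr2·OEt2, i-Pr2NEt, CH2Cl2, rt
Reagents that add atoms: none
Why: Soft-enolisation C-acylation: the magnesium-bound ketone is deprotonated at the unhindered CH2 of the ethyl group, not at the crowded methine B1, and the non-enolisable acid chloride acylates carbon to give the chelated β-diketone; the new CH(Me) centre is labile and needs no control.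

**Step 14**
Reactants: 26 diketo ester
Product: 28 spiro triketone (enol at the carbon next to CMe2), via dilithium dianion 27 (not isolated)
Conditions: LiN(i-Pr)2 (3.2 equiv), THF, −78 → 0 °C; then 1 M HCl
Reagents that add atoms: none
Why: Dieckmann (intramolecular Claisen) condensation of dianion 27: the last-formed carbanion terminus B1 attacks the non-enolisable ester to close six-membered ring A, and the ester carbon should approach B1 from the face that bears hydrogen on B2 (anti to isopropyl), which sets the spiro centre with the saturated carbonyl on the C1 side; formation of the stable triketone enolate makes the closure irreversible.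

**Step 15**
Reactants: 28 spiro triketone
Product: 29 CNP0307059.1 (target)
Conditions: TMSCHN2, MeOH/toluene (1:4), 0 °C → rt
Reagents that add atoms: trimethylsilyldiazomethane, C[Si](C)(C)C=[N+]=[N-]
Why: O-Methylation of the vinylogous acid with trimethylsilyldiazomethane; the enol oxygen beside CMe2 is more accessible than the oxygen beside the spiro carbon, which should place the methyl ether on the carbon next to CMe2 as in the target.

**Compound list**

1 | (+)-β-pinene, (1R,5R)-6,6-dimethyl-2-methylidenebicyclo[3.1.1]heptane | C=C1CC[C@@H]2C[C@H]1C2(C)C | starting material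
2 | (1S,5R)-nopinone, 6,6-dimethylbicyclo[3.1.1]heptan-2-one | O=C1CC[C@@H]2C[C@H]1C2(C)C | intermediate
3 | trimethyl phosphonoacetate | COC(=O)CP(=O)(OC)OC | starting material
4 | sodium phosphonate carbanion of 3 | [Na+].COC(=O)[CH-]P(=O)(OC)OC | intermediate (not isolated)
5 | methyl 2-(6,6-dimethylbicyclo[3.1.1]heptan-2-ylidene)acetate, E/Z mixture, pinane core as in 1 | COC(=O)C=C1CC[C@@H]2C[C@H]1C2(C)C | intermediate
6 | (3-bromopropoxy)(tert-butyl)dimethylsilane | CC(C)(C)[Si](C)(C)OCCCBr | starting material
7 | [3-(tert-butyldimethylsilyloxy)propyl]magnesium bromide | CC(C)(C)[Si](C)(C)OCCC[Mg]Br | intermediate (not isolated)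
8 | methyl trimethylsilyl ketene acetal of 9 | COC(O[Si](C)(C)C)=C[C@@]1(CCCO[Si](C)(C)C(C)(C)C)CC[C@@H]2C[C@H]1C2(C)C | intermediate (not isolated)
9 | methyl 2-{2-[3-(tert-butyldimethylsilyloxy)propyl]-6,6-dimethylbicyclo[3.1.1]heptan-2-yl}acetate; CH2CO2Me syn, silyloxypropyl anti | COC(=O)C[C@@]1(CCCO[Si](C)(C)C(C)(C)C)CC[C@@H]2C[C@H]1C2(C)C | intermediate
10 | isobutyraldehyde | CC(C)C=O | starting material
11 | lithium enolate of 9 | COC(O[Li])=C[C@@]1(CCCO[Si](C)(C)C(C)(C)C)CC[C@@H]2C[C@H]1C2(C)C | intermediate (not isolated)
12 | aldol adduct, methyl 2-{2-[3-(tert-butyldimethylsilyloxy)propyl]-6,6-dimethylbicyclo[3.1.1]heptan-2-yl}-3-hydroxy-4-methylpentanoate, mixture at the two new centres | COC(=O)C(C(O)C(C)C)[C@@]1(CCCO[Si](C)(C)C(C)(C)C)CC[C@@H]2C[C@H]1C2(C)C | intermediate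
13 | mesylate of 12 | COC(=O)C(C(OS(C)(=O)=O)C(C)C)[C@@]1(CCCO[Si](C)(C)C(C)(C)C)CC[C@@H]2C[C@H]1C2(C)C | intermediate (not isolated)
14 | conjugated ester, methyl 2-{2-[3-(tert-butyldimethylsilyloxy)propyl]-6,6-dimethylbicyclo[3.1.1]heptan-2-yl}-4-methylpent-2-enoate, E/Z mixture | COC(=O)C(=CC(C)C)[C@@]1(CCCO[Si](C)(C)C(C)(C)C)CC[C@@H]2C[C@H]1C2(C)C | intermediate
15 | potassium dienolate of 14 | COC(O[K])=C(C=C(C)C)[C@@]1(CCCO[Si](C)(C)C(C)(C)C)CC[C@@H]2C[C@H]1C2(C)C | intermediate (not isolated)
16 | deconjugated ester, methyl (2R)-2-{2-[3-(tert-butyldimethylsilyloxy)propyl]-6,6-dimethylbicyclo[3.1.1]heptan-2-yl}-4-methylpent-3-enoate; B1 = C2 of the pentenoate, R | COC(=O)[C@H](C=C(C)C)[C@@]1(CCCO[Si](C)(C)C(C)(C)C)CC[C@@H]2C[C@H]1C2(C)C | intermediate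
17 | primary alcohol from 16 (3-hydroxypropyl arm anti, B1 R) | COC(=O)[C@H](C=C(C)C)[C@@]1(CCCO)CC[C@@H]2C[C@H]1C2(C)C | intermediate
18 | carboxylic acid (2-carboxyethyl arm anti, B1 R) | COC(=O)[C@H](C=C(C)C)[C@@]1(CCC(=O)O)CC[C@@H]2C[C@H]1C2(C)C | intermediate
19 | N-hydroxyphthalimide | ON1C(=O)c2ccccc2C1=O | starting material
20 | N-acyloxyphthalimide of 18, radical precursor | COC(=O)[C@H](C=C(C)C)[C@@]1(CCC(=O)ON4C(=O)c5ccccc5C4=O)CC[C@@H]2C[C@H]1C2(C)C | intermediate
21 | ring B methyl ester, spiro at pinane C2; CO2Me on the C1 side, isopropyl on the C3 side, trans to each other | COC(=O)[C@@H]1[C@@H](C(C)C)CC[C@@]12CC[C@@H]3C[C@H]2C3(C)C | intermediate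
22 | ring B carboxylic acid | OC(=O)[C@@H]1[C@@H](C(C)C)CC[C@@]12CC[C@@H]3C[C@H]2C3(C)C | intermediate
23 | dilithium gem-diolate from 22 and EtLi | CCC(O[Li])(O[Li])[C@@H]1[C@@H](C(C)C)CC[C@@]12CC[C@@H]3C[C@H]2C3(C)C | intermediate (not isolated)
24 | ring B ethyl ketone (propanoyl on B1) | CCC(=O)[C@@H]1[C@@H](C(C)C)CC[C@@]12CC[C@@H]3C[C@H]2C3(C)C | intermediate
25 | methyl 3-chloro-2,2-dimethyl-3-oxopropanoate | COC(=O)C(C)(C)C(Cl)=O | starting material
26 | diketo ester, methyl 2,2,4-trimethyl-3,5-dioxopentanoate carrying the ring B unit at C5, CH(Me) centre unassigned | COC(=O)C(C)(C)C(=O)C(C)C(=O)[C@@H]1[C@@H](C(C)C)CC[C@@]12CC[C@@H]3C[C@H]2C3(C)C | intermediate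
27 | dilithium dianion of 26 (enolates at the CH(Me) carbon and at B1) | COC(=O)C(C)(C)C(O[Li])=C(C)C(O[Li])=C1[C@@H](C(C)C)CC[C@@]12CC[C@@H]3C[C@H]2C3(C)C | intermediate (not isolated)
28 | spiro triketone, drawn as the enol at the carbon next to CMe2; saturated carbonyl on the C1 side, enone carbonyl on the isopropyl side | OC1=C(C)C(=O)[C@@]2(C(=O)C1(C)C)[C@@H](C(C)C)CC[C@@]21CC[C@@H]2C[C@H]1C2(C)C | intermediate
29 | CNP0307059.1, methyl enol ether of 28 at the carbon next to CMe2 | COC1=C(C)C(=O)[C@@]2(C(=O)C1(C)C)[C@@H](C(C)C)CC[C@@]21CC[C@@H]2C[C@H]1C2(C)C | target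

**Totals.** Total step count: 15. Longest linear sequence: 15 steps, from 1 to 29.

**Steps most likely to fail**

Step 10. Hydrogen transfer to the primary radical, or its further reduction at the electrode, may overtake ring closure and give open-chain reduced ester, or the electrolysis may stall through electrode fouling. The fallback sets out from acid 18. Coupling with 1-hydroxypyridine-2(1H)-thione (N,N'-dicyclohexylcarbodiimide, DMAP, CH2Cl2, in the dark) gives the Barton ester F1. Irradiation of F1 with a tungsten lamp in benzene, with slow addition of t-BuSH, generates the same B3 radical in a thiyl-carried chain; 5-exo closure under the same B1 control and hydrogen transfer from the thiol bring the route back at 21.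

Step 14. The crowded methine B1 may resist the second deprotonation, so that an enolate oxygen rather than carbon attacks the ester, or the carbanion may fail to reach the neopentyl-type ester carbon while two adjacent quaternary centres form. The fallback sets out from ketone 24. C-Acylation with 2-cyano-2-methylpropanoyl chloride under the soft-enolisation conditions of step 13 gives the diketo nitrile F2. With LiN(i-Pr)2 its dianion adds through B1 to the slim nitrile carbon (Thorpe–Ziegler closure) to give the cyclic ketimine F3, and hydrolysis of F3 with aqueous HCl in THF brings the route back at 28.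

Step 3. The 1,4-addition may be too slow at the hindered β,β-disubstituted enoate, leaving starting enoate or 1,2-adducts. The fallback sets out from ketone 2. Knoevenagel condensation with dimethyl malonate (TiCl4, pyridine, THF) gives the more electrophilic alkylidene malonate F4. Addition of Grignard reagent 7 with CuI (cat.) from the same face gives the malonate F5, and Krapcho demethoxycarbonylation (LiCl, wet DMSO, 150 °C) brings the route back at 9.

**Further compounds**

F1 | step 10 | Barton ester of 18 (2-thioxopyridin-1(2H)-yl ester) | COC(=O)[C@H](C=C(C)C)[C@@]1(CCC(=O)ON3C=CC=CC3=S)CC[C@@H]2C[C@H]1C2(C)C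
F2 | step 14 | diketo nitrile, 2,2,4-trimethyl-3,5-dioxopentanenitrile carrying the ring B unit at the terminal ketone carbon | N#CC(C)(C)C(=O)C(C)C(=O)[C@@H]1[C@@H](C(C)C)CC[C@@]12CC[C@@H]3C[C@H]2C3(C)C
F3 | step 14 | cyclic ketimine of 28 (C=NH in place of the saturated carbonyl, enol at the carbon next to CMe2) | OC1=C(C)C(=O)[C@@]2(C(=N)C1(C)C)[C@@H](C(C)C)CC[C@@]21CC[C@@H]2C[C@H]1C2(C)C
F4 | step 3 | dimethyl 2-(6,6-dimethylbicyclo[3.1.1]heptan-2-ylidene)malonate | COC(=O)C(C(=O)OC)=C1CC[C@@H]2C[C@H]1C2(C)C
F5 | step 3 | dimethyl 2-{2-anti-[3-(tert-butyldimethylsilyloxy)propyl]-6,6-dimethylbicyclo[3.1.1]heptan-2-yl}malonate | COC(=O)C(C(=O)OC)[C@@]1(CCCO[Si](C)(C)C(C)(C)C)CC[C@@H]2C[C@H]1C2(C)C
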